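**Plan**
- Retrosynthesis: the free acid is traced back to its benzyl ester. The depside ester is then cut on both sides of its carbonyl carbon, at C1(ring A)–C(=O) and at C(=O)–O4(ring B), giving an aryl iodide, carbon monoxide and a phenol.
- Enabling feature: the ester carbonyl carbon lies between C1 of ring A (the dimethoxybenzoyl ring, flanked by OMe at C2 and propyl at C6) and O4 of ring B (the salicylic acid ring with CO2H at C1, OH at C2, pentyl at C6). As a one-carbon unit it can be delivered as CO on palladium, so no hindered acyl electrophile has to be attacked.
- Ring A fragment: the aryl–propyl bond by Kumada coupling, then a C–I bond para to one OMe. Ring B fragment: the C1–CO2 bond by carboxylation of olivetol, then a benzyl ester.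
- Forward order: both benzene rings are purchased and no ring is formed. The two arenes are joined through CO in step 5 and the benzyl group is removed in step 6.
- Stereochemistry: the target has no stereocentre and no stereogenic double bond, so nothing has to be set.

Key step: step 5

Assumption: carbon monoxide and propylmagnesium chloride are numbered as reactants because their carbon atoms end up in the skeleton.

**Route**

Step 1
Reactants: 1 1-bromo-3,5-dimethoxybenzene; 2 propylmagnesium chloride
Product: 3 1,3-dimethoxy-5-propylbenzene
Conditions: NiCl2(dppp) (2 mol %), THF, 0 °C to 50 °C; aq. NH4Cl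
Reagents that add atoms: none
Why: Kumada–Corriu coupling, in which NiCl2(dppp) is the standard catalyst for joining primary alkyl Grignard reagents to aryl bromides, the chelating diphosphine keeping β-hydride elimination slow so that the n-propyl group is transferred unchanged while the methyl ethers are inert.

Step 2
Reactants: 3 1,3-dimethoxy-5-propylbenzene
Product: 4 2-iodo-1,5-dimethoxy-3-propylbenzene
Conditions: N-iodosuccinimide (1.05 equiv), TFA (10 mol %), MeCN, 0 °C to rt, dark
Reagents that add atoms: N-iodosuccinimide, O=C1CCC(=O)N1I
Why: Electrophilic aromatic iodination, expected at the carbon next to propyl because it is para to one methoxy group, ortho to the other and less crowded than the site between the two methoxy groups, the two such carbons being equivalent by symmetry.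

Step 3
Reactants: 5 olivetol (5-pentylbenzene-1,3-diol)
Product: 7 olivetolic acid (2,4-dihydroxy-6-pentylbenzoic acid), via magnesium olivetolate chelate 6 (not isolated)
Conditions: MeOMgOCO2Me (2 M in DMF, 3 equiv), 120 °C, N2 stream; then ice-cold 2 M HCl
Reagents that add atoms: methoxymagnesium methyl carbonate (MeOMgOCO2Me), CO[Mg]OC(=O)OC
Why: Stiles carboxylation, a chelation-driven Kolbe–Schmitt-type reaction in which the magnesium phenoxide delivers CO2 to an ortho carbon and the six-membered magnesium salicylate chelate 6 pulls the equilibrium over, the carbon para to the second hydroxyl being the usual site of electrophilic attack in 5-alkylresorcinols.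

Step 4
Reactants: 7 olivetolic acid
Product: 8 benzyl 2,4-dihydroxy-6-pentylbenzoate
Conditions: BnBr (1.05 equiv), KHCO3 (1.2 equiv), DMF, rt
Reagents that add atoms: benzyl bromide, BrCc1ccccc1
Why: SN2 O-alkylation of a carboxylate, chemoselective because hydrogencarbonate deprotonates the carboxylic acid but not the phenols, as is routine for benzyl esters of 2,4-dihydroxybenzoic acids.

Step 5
Reactants: 4 2-iodo-1,5-dimethoxy-3-propylbenzene; 8 benzyl 2,4-dihydroxy-6-pentylbenzoate; 9 carbon monoxide
Product: 10 benzyl 4-(2,4-dimethoxy-6-propylbenzoyloxy)-2-hydroxy-6-pentylbenzoate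
Conditions: Pd(OAc)2 (5 mol %), Xantphos (6 mol %), Et3N (3 equiv), CO (1 atm, balloon), toluene, 90 °C; 8 in slight excess (1.2 equiv)
Reagents that add atoms: none
Why: Zerovalent palladium formed from Pd(OAc)2 and Xantphos adds oxidatively to the C–I bond of 4, CO inserts to give an aroyl divalent palladium species, the triethylammonium phenoxide of 8 replaces iodide on the metal, and C–O reductive elimination releases 10 and regenerates zerovalent palladium. The closest known reaction type is the palladium-catalysed aryloxycarbonylation of aryl iodides with phenols under atmospheric CO using wide-bite-angle diphosphines. No ring is closed and no stereocentre is formed; the two new bonds are C1 of ring A to the carbonyl carbon and the carbonyl carbon to O4 of ring B. The two ortho substituents of 4 are tolerable for an iodide in oxidative addition and favour migratory insertion by relief of strain, and the acyl group is passed to oxygen inside the coordination sphere, so the hindered carbonyl is never attacked from outside. The step needs site selectivity between the two phenols of 8: the 2-OH is tied up in a hydrogen bond to the ester carbonyl and flanked by the ester, whereas the 4-OH is open and the more acidic, so its phenoxide is the one that binds palladium, and the slight excess of 8 guards against double acylation.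

Step 6
Reactants: 10 benzyl 4-(2,4-dimethoxy-6-propylbenzoyloxy)-2-hydroxy-6-pentylbenzoate
Product: 11 4-(2,4-dimethoxy-6-propylbenzoyloxy)-2-hydroxy-6-pentylbenzoic acid
Conditions: H2 (1 atm), Pd/C (10% palladium on carbon), EtOAc, rt
Reagents that add atoms: none
Why: Catalytic hydrogenolysis of the benzylic C–O bond under neutral conditions frees the acid, while the aryl ester of the depside, the methyl ethers and the phenol carry no benzylic C–O bond and should remain intact.

**Compound list**
1 | 1-bromo-3,5-dimethoxybenzene | COc1cc(Br)cc(OC)c1 | starting material
2 | propylmagnesium chloride | CCC[Mg]Cl | starting material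
3 | 1,3-dimethoxy-5-propylbenzene | CCCc1cc(OC)cc(OC)c1 | intermediate
4 | 2-iodo-1,5-dimethoxy-3-propylbenzene | CCCc1cc(OC)cc(OC)c1I | intermediate
5 | olivetol (5-pentylbenzene-1,3-diol) | CCCCCc1cc(O)cc(O)c1 | starting material
6 | magnesium olivetolate chelate (cyclic magnesium salt through the carboxylate and the 2-oxide of 4-hydroxy-6-pentylsalicylate) | CCCCCc1cc(O)cc2O[Mg]OC(=O)c12 | intermediate
7 | olivetolic acid (2,4-dihydroxy-6-pentylbenzoic acid) | CCCCCc1cc(O)cc(O)c1C(=O)O | intermediate
8 | benzyl 2,4-dihydroxy-6-pentylbenzoate | CCCCCc1cc(O)cc(O)c1C(=O)OCc1ccccc1 | intermediate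
9 | carbon monoxide | [C-]#[O+] | starting material
10 | benzyl 4-(2,4-dimethoxy-6-propylbenzoyloxy)-2-hydroxy-6-pentylbenzoate | CCCCCc1cc(OC(=O)c2c(CCC)cc(OC)cc2OC)cc(O)c1C(=O)OCc1ccccc1 | intermediate
11 | 4-(2,4-dimethoxy-6-propylbenzoyloxy)-2-hydroxy-6-pentylbenzoic acid | CCCCCc1cc(OC(=O)c2c(CCC)cc(OC)cc2OC)cc(O)c1C(=O)O | target

**Count**
Total steps: 6. Longest linear sequence: 4 steps (steps 1, 2, 5, 6 or steps 3, 4, 5, 6).

**Steps most likely to fail**

1. Step 5. Oxidative addition into the doubly ortho-substituted, electron-rich C–I bond may be slow, so that protodeiodination or catalyst deactivation by phenoxide competes, and part of the acyl transfer may go to the 2-OH or occur twice. The fallback sets out from 4 and comes back to the route at 10. Iodide 4 would be treated with Mg turnings in THF to give (2,4-dimethoxy-6-propylphenyl)magnesium iodide F1. Dry CO2 would convert this into iodomagnesium 2,4-dimethoxy-6-propylbenzoate F2, and aqueous HCl would give 2,4-dimethoxy-6-propylbenzoic acid F3. F3 and phenol 8 would then be stirred with trifluoroacetic anhydride in toluene at room temperature. The mixed anhydride 2,4-dimethoxy-6-propylbenzoic trifluoroacetic anhydride F4 ionises to a stabilised acylium ion, which should acylate the open 4-OH of 8 to give 10.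

2. Step 3. Carboxylation may go in part to the carbon between the two hydroxyls, may stall at low conversion, and the acid may lose CO2 again on acidification or warming. The fallback sets out from 5 and comes back to the route at 7. Vilsmeier–Haack formylation of olivetol 5 (POCl3, DMF, 0 °C to rt) should give the aryl iminium salt N-[(2,4-dihydroxy-6-pentylphenyl)methylidene]-N-methylmethanaminium chloride F5. Aqueous work-up hydrolyses it to 2,4-dihydroxy-6-pentylbenzaldehyde F6. Lindgren oxidation (NaClO2, NaH2PO4, sulfamic acid as chlorine scavenger, aqueous dioxane, 0 °C) would then convert the aldehyde into acid 7.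

3. Step 2. Iodination may go partly to the carbon between the two methoxy groups or a second time, and the acid catalyst may cause iodine to migrate or be lost. The fallback sets out from 3 and comes back to the route at 4. Bromination with N-bromosuccinimide in MeCN at 0 °C, which is reliably para-selective for methoxyarenes, should give 2-bromo-1,5-dimethoxy-3-propylbenzene F7. Bromine–lithium exchange with n-BuLi in THF at −78 °C would give (2,4-dimethoxy-6-propylphenyl)lithium F8, and quenching with I2 places iodine on the same carbon to give 4.

**Further compounds**
F1 | step 5 | (2,4-dimethoxy-6-propylphenyl)magnesium iodide | CCCc1cc(OC)cc(OC)c1[Mg]I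
F2 | step 5 | iodomagnesium 2,4-dimethoxy-6-propylbenzoate | CCCc1cc(OC)cc(OC)c1C(=O)O[Mg]I
F3 | step 5 | 2,4-dimethoxy-6-propylbenzoic acid | CCCc1cc(OC)cc(OC)c1C(=O)O
F4 | step 5 | 2,4-dimethoxy-6-propylbenzoic trifluoroacetic anhydride | CCCc1cc(OC)cc(OC)c1C(=O)OC(=O)C(F)(F)F
F5 | step 3 | N-[(2,4-dihydroxy-6-pentylphenyl)methylidene]-N-methylmethanaminium chloride | CCCCCc1cc(O)cc(O)c1C=[N+](C)C.[Cl-]
F6 | step 3 | 2,4-dihydroxy-6-pentylbenzaldehyde | CCCCCc1cc(O)cc(O)c1C=O
F7 | step 2 | 2-bromo-1,5-dimethoxy-3-propylbenzene | CCCc1cc(OC)cc(OC)c1Br
F8 | step 2 | (2,4-dimethoxy-6-propylphenyl)lithium | [Li]c1c(CCC)cc(OC)cc1OC
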